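**Retrosynthetic overview** (locants are those of the bicyclo[8.2.0]dodecane name of the target: C1 = C–Me, C10 = ring-fusion CH, C11 = ring CH2, C12 = CH–isopropenyl; ring A = cyclobutane C1/C10/C11/C12, ring B = ten-membered ring)
1. Ring B is formed last, at C7–C8, by an intramolecular B-alkyl Suzuki–Miyaura coupling (2-triflyloxy-1-alkene at C7, hydroborated vinyl group on C10); the ester is then α-methylenated.
2. C4–C5 comes from a Cu-catalysed asymmetric conjugate addition of a Grignard reagent (C5–C7 piece, C6 set by an Evans aldol) to an enoate that hangs on ring A.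
3. Ring A is formed first: a photochemical Wolff ring contraction of an α-diazocyclopentanone makes C11–C12 and pushes the ketone carbon out onto C12, where it later becomes the isopropenyl carbon.
4. The cyclopentanone comes from (R)-4-silyloxycyclopentenone by anti-selective Cu-catalysed Grignard conjugate additions (vinyl gives C10; butenyl gives quaternary C1, trans to the vinyl group).
5. Enabling feature: in ring A, C12 carries one exocyclic carbon and sits between the ring CH2 (C11) and the fully substituted C1. This is the retron of a Wolff contraction of the five-membered ring C1–C10–C11–C(=O)–C12; quaternary C1 fixes the diazo site (through the conjugate-addition enolate) and leaves the carbene no hydrogen to shift.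

Key step: step 5

Remark (assumption): in step 14 the (R,Sp) enantiomer of the ferrocenyl diphosphine is taken to deliver the alkyl group to the Re face of the β-carbon; if the facial sense is the opposite, the mirror-image ligand is used.

**Route**

Step 1
Reactants: 1 (4R)-4-[(tert-butyldimethylsilyl)oxy]cyclopent-2-en-1-one
Product: 3 (4S)-4-ethenylcyclopent-2-en-1-one, via trans-3-ethenyl-4-silyloxycyclopentanone 2 (not isolated)
Conditions: CH2=CHMgBr, CuBr·SMe2 (10 mol %), THF, −78 °C; aq NH4Cl; then DBU, CH2Cl2, 0 °C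
Reagents that add atoms: vinylmagnesium bromide C=C[Mg]Br
Why: Cu-catalysed 1,4-addition of the Grignard reagent should occur anti to the silyloxy group and E1cB loss of silanol then gives the transposed enone, so the (R) centre that is lost fixes the new vinyl-bearing centre (future C10) as (S).

Step 2
Reactants: 3 (4S)-4-ethenylcyclopent-2-en-1-one
Product: 5 (4S)-4-ethenyl-3-methylcyclopent-2-en-1-one, via silyl enol ether 4 (not isolated)
Conditions: MeMgBr, CuBr·SMe2 (5 mol %), Me3SiCl, HMPA, THF, −78 °C; then Pd(OAc)2 (10 mol %), O2 (1 atm), DMSO, rt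
Reagents that add atoms: methylmagnesium bromide C[Mg]Br; chlorotrimethylsilane C[Si](C)(C)Cl (to 4)
Why: Silyl-chloride-accelerated Cu-catalysed conjugate addition followed by Saegusa–Ito oxidation of the regiodefined silyl enol ether should put the methyl group on the β-carbon of a regenerated enone without touching the vinyl-bearing centre.

Step 3
Reactants: 5 (4S)-4-ethenyl-3-methylcyclopent-2-en-1-one
Product: 6 {[(3S,4S)-3-(but-3-en-1-yl)-4-ethenyl-3-methylcyclopent-1-en-1-yl]oxy}trimethylsilane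
Conditions: CH2=CHCH2CH2MgBr, CuBr·SMe2 (10 mol %), Me3SiCl, HMPA, THF, −78 °C; Et3N, pentane work-up
Reagents that add atoms: but-3-en-1-ylmagnesium bromide C=CCC[Mg]Br; chlorotrimethylsilane C[Si](C)(C)Cl
Why: Cu-catalysed conjugate addition to the β-methyl enone should build the quaternary centre (future C1) with the butenyl group anti to the adjacent vinyl group, and silyl trapping stores the enolate on the carbon next to that quaternary centre.

Step 4
Reactants: 6 {[(3S,4S)-3-(but-3-en-1-yl)-4-ethenyl-3-methylcyclopent-1-en-1-yl]oxy}trimethylsilane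
Product: 8 (3S,4S)-3-(but-3-en-1-yl)-2-diazo-4-ethenyl-3-methylcyclopentan-1-one, via 2-trifluoroacetyl ketone 7 (not isolated)
Conditions: MeLi, THF, 0 °C; CF3CO2CH2CF3, −78 °C; then MeSO2N3, Et3N, H2O, MeCN, rt
Reagents that add atoms: 2,2,2-trifluoroethyl trifluoroacetate O=C(OCC(F)(F)F)C(F)(F)F (to 7); methanesulfonyl azide CS(=O)(=O)N=[N+]=[N-]
Why: MeLi should regenerate the lithium enolate with its regiochemistry intact, and C-trifluoroacetylation followed by detrifluoroacetylative (Regitz-type) diazo transfer places the diazo group only on the carbon between the carbonyl and the quaternary centre.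

Step 5
Reactants: 8 (3S,4S)-3-(but-3-en-1-yl)-2-diazo-4-ethenyl-3-methylcyclopentan-1-one
Product: 10 (2S,3S)-2-(but-3-en-1-yl)-3-ethenyl-N-methoxy-N,2-dimethylcyclobutane-1-carboxamide (C1 epimers), via cyclobutylidene ketene 9 (not isolated)
Conditions: hν (medium-pressure Hg lamp, Pyrex, λ > 300 nm), MeNHOMe (5 equiv), THF, 0 °C
Reagents that add atoms: N,O-dimethylhydroxylamine CNOC
Why: Photolysis should expel N2 while the ring CH2 (future C11) migrates from the carbonyl carbon to the diazo carbon (future C12) in a concerted Wolff rearrangement of the s-cis-locked cyclic diazo ketone, and the amine traps the resulting ketene as the Weinreb amide. The closest known reaction type is the photo-Wolff ring contraction of 2-diazocyclopentanones to cyclobutanecarboxylic acid derivatives. Ring A is closed by this 1,2-shift (five-membered to four-membered ring), with the former carbonyl carbon extruded to the exocyclic position that the isopropenyl carbon occupies in the target. No existing stereocentre takes part: C1 and C10 keep the trans relation from steps 1–3, the migrating carbon is a CH2, and C12 arises by protonation of the amide enol as an epimer mixture that step 6 corrects thermodynamically. The step needs regioselectivity (which α-carbon bears N2) and chemoselectivity (Wolff shift against carbene 1,2-H shift, alkene cyclopropanation and ketene [2+2]). The first is secured by the enolate of step 3, the second by the quaternary C1 next to the carbene carbon, by direct irradiation of the s-cis diazo ketone and by excess amine that intercepts the ketene.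

Step 6
Reactants: 10 (2S,3S)-2-(but-3-en-1-yl)-3-ethenyl-N-methoxy-N,2-dimethylcyclobutane-1-carboxamide (C1 epimers)
Product: 11 1-[(1S,2S,3S)-2-(but-3-en-1-yl)-3-ethenyl-2-methylcyclobutyl]ethan-1-one
Conditions: MeMgBr, THF, 0 °C; aq NH4Cl; then K2CO3, MeOH, rt
Reagents that add atoms: methylmagnesium bromide C[Mg]Br
Why: Weinreb ketone synthesis followed by base equilibration of the enolisable centre should place the acetyl group cis to the ring methyl and cis-1,3 to the vinyl group, the epimer in which acetyl, vinyl and butenyl are all pseudo-equatorial on the puckered ring.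

Step 7
Reactants: 11 1-[(1S,2S,3S)-2-(but-3-en-1-yl)-3-ethenyl-2-methylcyclobutyl]ethan-1-one
Product: 12 (1S,2S,3R)-2-(but-3-en-1-yl)-1-ethenyl-2-methyl-3-(prop-1-en-2-yl)cyclobutane
Conditions: Ph3PCH3Br, KOtBu, THF, 0 °C → reflux
Reagents that add atoms: methyltriphenylphosphonium bromide C[P+](c1ccccc1)(c1ccccc1)c1ccccc1.[Br-]
Why: Wittig methylenation converts the acetyl group into the isopropenyl group, and the α-centre is already the thermodynamic epimer so the basic ylide cannot erode it.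

Step 8
Reactants: 12 (1S,2S,3R)-2-(but-3-en-1-yl)-1-ethenyl-2-methyl-3-(prop-1-en-2-yl)cyclobutane; 13 methyl acrylate
Product: 14 methyl (2E)-5-[(1S,2S,4R)-2-ethenyl-1-methyl-4-(prop-1-en-2-yl)cyclobutyl]pent-2-enoate
Conditions: second-generation Grubbs catalyst (5 mol %), 13 (5 equiv), CH2Cl2, 40 °C
Reagents that add atoms: none
Why: Olefin cross-metathesis should occur at the unhindered butenyl terminus to give the (E)-enoate, because the ring vinyl group (next to a quaternary carbon) and the 1,1-disubstituted isopropenyl group are slow partners and ring closure would need a trans-fused cyclohexene on the cyclobutane.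

Step 9
Reactants: 15 5-methylhex-4-enoic acid; 16 (4S)-4-benzyl-1,3-oxazolidin-2-one
Product: 18 (4S)-4-benzyl-3-(5-methylhex-4-enoyl)-1,3-oxazolidin-2-one, via mixed pivalic anhydride 17 (not isolated)
Conditions: t-BuCOCl, Et3N, THF, −20 °C; then 16, LiCl, rt
Reagents that add atoms: pivaloyl chloride CC(C)(C)C(=O)Cl (to 17)
Why: N-acylation of the oxazolidinone through the mixed anhydride is a standard way to attach the Evans auxiliary.

Step 10
Reactants: 18 (4S)-4-benzyl-3-(5-methylhex-4-enoyl)-1,3-oxazolidin-2-one; 19 acetaldehyde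
Product: 20 (4S)-4-benzyl-3-[(2S,3R)-3-hydroxy-2-(3-methylbut-2-en-1-yl)butanoyl]-1,3-oxazolidin-2-one
Conditions: Bu2BOTf, iPr2NEt, CH2Cl2, −78 → 0 °C; pH 7 buffer, MeOH, H2O2
Reagents that add atoms: none
Why: Evans syn-aldol reaction through the Z-boron enolate and a chair transition state, with the benzyl group shielding one enolate face, should set the prenyl-bearing centre (future C6) as (2S); the carbinol centre is oxidised later.

Step 11
Reactants: 20 (4S)-4-benzyl-3-[(2S,3R)-3-hydroxy-2-(3-methylbut-2-en-1-yl)butanoyl]-1,3-oxazolidin-2-one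
Product: 21 (4S)-4-benzyl-3-[(2S,3R)-3-[(tert-butyldimethylsilyl)oxy]-2-(3-methylbut-2-en-1-yl)butanoyl]-1,3-oxazolidin-2-one
Conditions: t-BuMe2SiOTf, 2,6-lutidine, CH2Cl2, −78 °C
Reagents that add atoms: tert-butyldimethylsilyl triflate CC(C)(C)[Si](C)(C)OS(=O)(=O)C(F)(F)F
Why: O-silylation masks the future ketone oxygen so that a Grignard reagent can be made from this fragment.

Step 12
Reactants: 21 (4S)-4-benzyl-3-[(2S,3R)-3-[(tert-butyldimethylsilyl)oxy]-2-(3-methylbut-2-en-1-yl)butanoyl]-1,3-oxazolidin-2-one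
Product: 22 (2R,3R)-3-[(tert-butyldimethylsilyl)oxy]-2-(3-methylbut-2-en-1-yl)butan-1-ol
Conditions: LiBH4, MeOH (1 equiv), Et2O, 0 °C
Reagents that add atoms: none
Why: Reductive cleavage of the N-acyl oxazolidinone with LiBH4 gives the primary alcohol without epimerising the α-centre and returns the auxiliary.

Step 13
Reactants: 22 (2R,3R)-3-[(tert-butyldimethylsilyl)oxy]-2-(3-methylbut-2-en-1-yl)butan-1-ol
Product: 23 {[(2R,3S)-3-(bromomethyl)-6-methylhept-5-en-2-yl]oxy}(tert-butyl)dimethylsilane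
Conditions: CBr4, PPh3, CH2Cl2, 0 °C
Reagents that add atoms: carbon tetrabromide BrC(Br)(Br)Br
Why: Appel bromination converts the primary alcohol into the bromide under neutral conditions that leave the silyl ether and the alkene alone.

Step 14
Reactants: 23 {[(2R,3S)-3-(bromomethyl)-6-methylhept-5-en-2-yl]oxy}(tert-butyl)dimethylsilane; 14 methyl (2E)-5-[(1S,2S,4R)-2-ethenyl-1-methyl-4-(prop-1-en-2-yl)cyclobutyl]pent-2-enoate
Product: 25 methyl (3S,5S,6R)-6-[(tert-butyldimethylsilyl)oxy]-3-{2-[(1S,2S,4R)-2-ethenyl-1-methyl-4-(prop-1-en-2-yl)cyclobutyl]ethyl}-5-(3-methylbut-2-en-1-yl)heptanoate, via Grignard reagent 24 (not isolated)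
Conditions: Mg, Et2O; then 14, CuBr·SMe2 (5 mol %), (R)-1-[(S)-2-(diphenylphosphino)ferrocenyl]ethyldicyclohexylphosphine (6 mol %), t-BuOMe, −75 °C; aq NH4Cl
Reagents that add atoms: magnesium [Mg] (to 24)
Why: Cu-catalysed asymmetric conjugate addition of a Grignard reagent to an α,β-unsaturated ester joins the two fragments at C4–C5, and the chiral ferrocenyl diphosphine should deliver the alkyl group to the Re face of the β-carbon to set (S) at the future C4, the existing centres being remote from the reacting alkene.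

Step 15
Reactants: 25 methyl (3S,5S,6R)-6-[(tert-butyldimethylsilyl)oxy]-3-{2-[(1S,2S,4R)-2-ethenyl-1-methyl-4-(prop-1-en-2-yl)cyclobutyl]ethyl}-5-(3-methylbut-2-en-1-yl)heptanoate
Product: 26 methyl (3S,5S,6R)-3-{2-[(1S,2S,4R)-2-ethenyl-1-methyl-4-(prop-1-en-2-yl)cyclobutyl]ethyl}-6-hydroxy-5-(3-methylbut-2-en-1-yl)heptanoate
Conditions: Bu4NF, THF, rt
Reagents that add atoms: none
Why: Fluoride desilylation frees the secondary alcohol, and lactonisation onto the ester would need a seven-membered ring and should be slow.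

Step 16
Reactants: 26 methyl (3S,5S,6R)-3-{2-[(1S,2S,4R)-2-ethenyl-1-methyl-4-(prop-1-en-2-yl)cyclobutyl]ethyl}-6-hydroxy-5-(3-methylbut-2-en-1-yl)heptanoate
Product: 27 methyl (3S,5S)-3-{2-[(1S,2S,4R)-2-ethenyl-1-methyl-4-(prop-1-en-2-yl)cyclobutyl]ethyl}-5-(3-methylbut-2-en-1-yl)-6-oxoheptanoate
Conditions: Dess–Martin periodinane, NaHCO3, CH2Cl2, rt
Reagents that add atoms: none
Why: Dess–Martin oxidation gives the methyl ketone under buffered, non-basic conditions that should not epimerise the adjacent prenyl-bearing centre.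

Step 17
Reactants: 27 methyl (3S,5S)-3-{2-[(1S,2S,4R)-2-ethenyl-1-methyl-4-(prop-1-en-2-yl)cyclobutyl]ethyl}-5-(3-methylbut-2-en-1-yl)-6-oxoheptanoate
Product: 28 methyl (3S,5S)-3-{2-[(1S,2S,4R)-2-ethenyl-1-methyl-4-(prop-1-en-2-yl)cyclobutyl]ethyl}-5-(3-methylbut-2-en-1-yl)-6-{[(trifluoromethyl)sulfonyl]oxy}hept-6-enoate
Conditions: KN(SiMe3)2, THF, −78 °C; PhNTf2
Reagents that add atoms: N-phenylbis(trifluoromethanesulfonimide) O=S(=O)(N(c1ccccc1)S(=O)(=O)C(F)(F)F)C(F)(F)F
Why: Kinetic deprotonation of the methyl ketone on its methyl side (more acidic than the ester α-CH2 and less hindered than the tertiary α-CH) and O-triflation should give the 2-triflyloxy-1-alkene that carries the future exocyclic methylene.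

Step 18
Reactants: 28 methyl (3S,5S)-3-{2-[(1S,2S,4R)-2-ethenyl-1-methyl-4-(prop-1-en-2-yl)cyclobutyl]ethyl}-5-(3-methylbut-2-en-1-yl)-6-{[(trifluoromethyl)sulfonyl]oxy}hept-6-enoate
Product: 30 methyl 2-[(1S,4S,6S,10R,12R)-1-methyl-7-methylidene-6-(3-methylbut-2-en-1-yl)-12-(prop-1-en-2-yl)bicyclo[8.2.0]dodecan-4-yl]acetate, via B-alkyldicyclohexylborane 29 (not isolated)
Conditions: (c-C6H11)2BH, THF, 0 °C → rt; then slow addition to Pd(dppf)Cl2 (15 mol %), AsPh3, Cs2CO3, H2O, DMF/THF, 50 °C (final 2 mM)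
Reagents that add atoms: dicyclohexylborane B(C1CCCCC1)C1CCCCC1 (to 29)
Why: The hindered dialkylborane should hydroborate only the monosubstituted vinyl group (the isopropenyl, prenyl and triflyloxy alkenes are far slower), and intramolecular B-alkyl Suzuki–Miyaura coupling (oxidative addition of the alkenyl triflate to zerovalent palladium, transmetalation of the primary alkyl group, reductive elimination) closes ring B at C7–C8 with the exocyclic methylene already in place and no new stereocentre.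

Step 19
Reactants: 30 methyl 2-[(1S,4S,6S,10R,12R)-1-methyl-7-methylidene-6-(3-methylbut-2-en-1-yl)-12-(prop-1-en-2-yl)bicyclo[8.2.0]dodecan-4-yl]acetate
Product: 33 methyl 2-[(1S,4S,6R,10R,12R)-1-methyl-7-methylidene-6-(3-methylbut-2-en-1-yl)-12-(prop-1-en-2-yl)bicyclo[8.2.0]dodecan-4-yl]prop-2-enoate (target), via Mannich base 31 (not isolated), via trimethylammonium iodide 32 (not isolated)
Conditions: LiN(iPr)2, THF, −78 °C; CH2=NMe2+ I−, −78 °C → rt; then MeI, MeOH, rt; then NaHCO3, CH2Cl2/H2O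
Reagents that add atoms: Eschenmoser's salt C=[N+](C)C.[I-]; iodomethane CI (to 32)
Why: Mannich reaction of the ester enolate with the iminium salt, N-methylation and E1cB elimination of trimethylamine is the standard α-methylenation of an ester, and C4 is not deprotonated under these conditions.

**Compound list**

1 | (4R)-4-[(tert-butyldimethylsilyl)oxy]cyclopent-2-en-1-one | O=C1C=C[C@H](O[Si](C)(C)C(C)(C)C)C1 | starting material
2 | (3S,4R)-4-[(tert-butyldimethylsilyl)oxy]-3-ethenylcyclopentan-1-one (trans) | O=C1C[C@@H](C=C)[C@H](O[Si](C)(C)C(C)(C)C)C1 | intermediate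
3 | (4S)-4-ethenylcyclopent-2-en-1-one | O=C1C=C[C@H](C=C)C1 | intermediate
4 | {[(3S,4S)-4-ethenyl-3-methylcyclopent-1-en-1-yl]oxy}trimethylsilane (methyl trans to ethenyl) | C[Si](C)(C)OC1=C[C@@H](C)[C@H](C=C)C1 | intermediate
5 | (4S)-4-ethenyl-3-methylcyclopent-2-en-1-one | O=C1C=C(C)[C@H](C=C)C1 | intermediate
6 | {[(3S,4S)-3-(but-3-en-1-yl)-4-ethenyl-3-methylcyclopent-1-en-1-yl]oxy}trimethylsilane (butenyl trans to ethenyl) | C[Si](C)(C)OC1=C[C@@](C)(CCC=C)[C@H](C=C)C1 | intermediate
7 | (3S,4S)-3-(but-3-en-1-yl)-4-ethenyl-3-methyl-2-(trifluoroacetyl)cyclopentan-1-one (C2 epimers or enol) | O=C1C(C(=O)C(F)(F)F)[C@@](C)(CCC=C)[C@H](C=C)C1 | intermediate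
8 | (3S,4S)-3-(but-3-en-1-yl)-2-diazo-4-ethenyl-3-methylcyclopentan-1-one | O=C1C(=[N+]=[N-])[C@@](C)(CCC=C)[C@H](C=C)C1 | intermediate
9 | [(2S,3S)-2-(but-3-en-1-yl)-3-ethenyl-2-methylcyclobutylidene]methanone (ketene) | O=C=C1C[C@@H](C=C)[C@]1(C)CCC=C | intermediate
10 | (2S,3S)-2-(but-3-en-1-yl)-3-ethenyl-N-methoxy-N,2-dimethylcyclobutane-1-carboxamide (mixture of C1 epimers) | CON(C)C(=O)C1C[C@@H](C=C)[C@]1(C)CCC=C | intermediate
11 | 1-[(1S,2S,3S)-2-(but-3-en-1-yl)-3-ethenyl-2-methylcyclobutyl]ethan-1-one (acetyl cis to ring methyl and cis to ethenyl) | CC(=O)[C@H]1C[C@@H](C=C)[C@]1(C)CCC=C | intermediate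
12 | (1S,2S,3R)-2-(but-3-en-1-yl)-1-ethenyl-2-methyl-3-(prop-1-en-2-yl)cyclobutane | C=C(C)[C@H]1C[C@@H](C=C)[C@]1(C)CCC=C | intermediate
13 | methyl acrylate | C=CC(=O)OC | starting material
14 | methyl (2E)-5-[(1S,2S,4R)-2-ethenyl-1-methyl-4-(prop-1-en-2-yl)cyclobutyl]pent-2-enoate | C=C(C)[C@H]1C[C@@H](C=C)[C@]1(C)CC/C=C/C(=O)OC | intermediate
15 | 5-methylhex-4-enoic acid | CC(C)=CCCC(=O)O | starting material
16 | (4S)-4-benzyl-1,3-oxazolidin-2-one | O=C1N[C@@H](Cc2ccccc2)CO1 | starting material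
17 | 5-methylhex-4-enoic pivalic anhydride | CC(C)=CCCC(=O)OC(=O)C(C)(C)C | intermediate
18 | (4S)-4-benzyl-3-(5-methylhex-4-enoyl)-1,3-oxazolidin-2-one | CC(C)=CCCC(=O)N1[C@@H](Cc2ccccc2)COC1=O | intermediate
19 | acetaldehyde | CC=O | starting material
20 | (4S)-4-benzyl-3-[(2S,3R)-3-hydroxy-2-(3-methylbut-2-en-1-yl)butanoyl]-1,3-oxazolidin-2-one | C[C@@H](O)[C@H](CC=C(C)C)C(=O)N1[C@@H](Cc2ccccc2)COC1=O | intermediate
21 | (4S)-4-benzyl-3-[(2S,3R)-3-[(tert-butyldimethylsilyl)oxy]-2-(3-methylbut-2-en-1-yl)butanoyl]-1,3-oxazolidin-2-one | C[C@@H](O[Si](C)(C)C(C)(C)C)[C@H](CC=C(C)C)C(=O)N1[C@@H](Cc2ccccc2)COC1=O | intermediate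
22 | (2R,3R)-3-[(tert-butyldimethylsilyl)oxy]-2-(3-methylbut-2-en-1-yl)butan-1-ol | C[C@@H](O[Si](C)(C)C(C)(C)C)[C@H](CC=C(C)C)CO | intermediate
23 | {[(2R,3S)-3-(bromomethyl)-6-methylhept-5-en-2-yl]oxy}(tert-butyl)dimethylsilane | C[C@@H](O[Si](C)(C)C(C)(C)C)[C@H](CC=C(C)C)CBr | intermediate
24 | {(2S,3R)-3-[(tert-butyldimethylsilyl)oxy]-2-(3-methylbut-2-en-1-yl)butyl}magnesium bromide | C[C@@H](O[Si](C)(C)C(C)(C)C)[C@H](CC=C(C)C)C[Mg]Br | intermediate
25 | methyl (3S,5S,6R)-6-[(tert-butyldimethylsilyl)oxy]-3-{2-[(1S,2S,4R)-2-ethenyl-1-methyl-4-(prop-1-en-2-yl)cyclobutyl]ethyl}-5-(3-methylbut-2-en-1-yl)heptanoate | C=C(C)[C@H]1C[C@@H](C=C)[C@]1(C)CC[C@H](CC(=O)OC)C[C@@H](CC=C(C)C)[C@@H](C)O[Si](C)(C)C(C)(C)C | intermediate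
26 | methyl (3S,5S,6R)-3-{2-[(1S,2S,4R)-2-ethenyl-1-methyl-4-(prop-1-en-2-yl)cyclobutyl]ethyl}-6-hydroxy-5-(3-methylbut-2-en-1-yl)heptanoate | C=C(C)[C@H]1C[C@@H](C=C)[C@]1(C)CC[C@H](CC(=O)OC)C[C@@H](CC=C(C)C)[C@@H](C)O | intermediate
27 | methyl (3S,5S)-3-{2-[(1S,2S,4R)-2-ethenyl-1-methyl-4-(prop-1-en-2-yl)cyclobutyl]ethyl}-5-(3-methylbut-2-en-1-yl)-6-oxoheptanoate | C=C(C)[C@H]1C[C@@H](C=C)[C@]1(C)CC[C@H](CC(=O)OC)C[C@@H](CC=C(C)C)C(C)=O | intermediate
28 | methyl (3S,5S)-3-{2-[(1S,2S,4R)-2-ethenyl-1-methyl-4-(prop-1-en-2-yl)cyclobutyl]ethyl}-5-(3-methylbut-2-en-1-yl)-6-{[(trifluoromethyl)sulfonyl]oxy}hept-6-enoate | C=C(C)[C@H]1C[C@@H](C=C)[C@]1(C)CC[C@H](CC(=O)OC)C[C@@H](CC=C(C)C)C(=C)OS(=O)(=O)C(F)(F)F | intermediate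
29 | B-alkyldicyclohexylborane from anti-Markovnikov hydroboration of the ring vinyl group of 28 (CH2CH2B(c-C6H11)2 on the cyclobutane; all other centres as in 28) | C=C(C)[C@H]1C[C@@H](CCB(C2CCCCC2)C2CCCCC2)[C@]1(C)CC[C@H](CC(=O)OC)C[C@@H](CC=C(C)C)C(=C)OS(=O)(=O)C(F)(F)F | intermediate
30 | methyl 2-[(1S,4S,6S,10R,12R)-1-methyl-7-methylidene-6-(3-methylbut-2-en-1-yl)-12-(prop-1-en-2-yl)bicyclo[8.2.0]dodecan-4-yl]acetate | C=C1CC[C@@H]2C[C@H](C(=C)C)[C@@]2(C)CC[C@H](CC(=O)OC)C[C@H]1CC=C(C)C | intermediate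
31 | methyl 3-(dimethylamino)-2-[(1S,4S,6S,10R,12R)-1-methyl-7-methylidene-6-(3-methylbut-2-en-1-yl)-12-(prop-1-en-2-yl)bicyclo[8.2.0]dodecan-4-yl]propanoate (epimers at the new α-carbon) | C=C1CC[C@@H]2C[C@H](C(=C)C)[C@@]2(C)CC[C@H](C(CN(C)C)C(=O)OC)C[C@H]1CC=C(C)C | intermediate
32 | trimethylammonium iodide of 31 (N-methylated Mannich base) | C=C1CC[C@@H]2C[C@H](C(=C)C)[C@@]2(C)CC[C@H](C(C[N+](C)(C)C)C(=O)OC)C[C@H]1CC=C(C)C.[I-] | intermediate
33 | methyl 2-[(1S,4S,6R,10R,12R)-1-methyl-7-methylidene-6-(3-methylbut-2-en-1-yl)-12-(prop-1-en-2-yl)bicyclo[8.2.0]dodecan-4-yl]prop-2-enoate | C=C1CC[C@@H]2C[C@H](C(=C)C)[C@@]2(C)CC[C@H](C(=C)C(=O)OC)C[C@H]1CC=C(C)C | target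

**Step count and risks**

Total: 19 steps. Longest linear sequence: 14 steps (steps 1–8, then 14–19); the side-chain branch (steps 9–13) joins at step 14.

Steps most likely to fail:

1. Step 18. What may go wrong: reductive elimination has to take place from a strained eleven-membered palladacycle, so intermolecular coupling (oligomerisation), protodeboronation and β-hydride elimination may outrun ring closure. Fallback, from 28 back to 30: hydroboration with (c-C6H11)2BH followed by NaBO3 oxidation should give the primary alcohol F1, and Dess–Martin oxidation the aldehyde F2. An intramolecular Nozaki–Hiyama–Kishi coupling of the alkenyl triflate with the aldehyde (CrCl2, catalytic NiCl2, DMSO/THF, high dilution) closes ring B at the same C7–C8 bond as the cyclic allylic alcohol F3. Acylation with ClCO2Me/pyridine gives the allylic methyl carbonate F4. Formate reduction of its π-allyl complex (Pd(OAc)2, PBu3, HCO2NH4), with hydride delivered to the more substituted allyl terminus, keeps the exocyclic methylene and gives 30.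

2. Step 5. What may go wrong: the photogenerated carbene may be lost to cyclopropanation of the butenyl group or to C–H insertion, and the strained product may undergo secondary photochemistry, so that ring contraction is inefficient. Fallback, from 6 back to 10, forming the same C11–C12 bond by enolate alkylation:
   - K2CO3/MeOH should give the ketone F5.
   - LiN(iPr)2 at −78 °C deprotonates the CH2 remote from the quaternary carbon, and MoO5·pyridine·HMPA hydroxylates it to the α′-hydroxy ketone F6.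
   - Pb(OAc)4 in MeOH cleaves this to the aldehyde ester F7, which is reduced at once with NaBH4 and lactonises to the δ-lactone F8.
   - Me2AlN(OMe)Me (from AlMe3 and MeNHOMe·HCl) opens the lactone to the hydroxy Weinreb amide F9, and MsCl/Et3N gives the mesylate F10.
   - KN(SiMe3)2 closes the four-membered ring by 4-exo-tet alkylation of the amide enolate, arriving at 10.

3. Step 14. What may go wrong: poor facial selectivity at the β-carbon when two chiral partners meet under catalyst control, or competing 1,2-addition to the ester at low conversion. Fallback, from 14 back to 25: LiOH hydrolysis should give the acid F11, and acylation of lithiated (S)-4-phenyl-1,3-oxazolidin-2-one through the mixed pivalic anhydride the N-enoyl imide F12. Addition of the organocopper reagent from Grignard reagent 24 and stoichiometric CuBr·SMe2 to the chelated s-cis imide, anti to the phenyl group, gives the conjugate adduct F13 under auxiliary control. Methanolysis (NaOMe, MeOH) gives 25 and returns the auxiliary.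

**Further compounds**

F1 | step 18 | primary alcohol from hydroboration–oxidation of the ring vinyl group of 28 (CH2CH2OH on the cyclobutane) | C=C(C)[C@H]1C[C@@H](CCO)[C@]1(C)CC[C@H](CC(=O)OC)C[C@@H](CC=C(C)C)C(=C)OS(=O)(=O)C(F)(F)F
F2 | step 18 | aldehyde from oxidation of F1 (CH2CHO on the cyclobutane) | C=C(C)[C@H]1C[C@@H](CC=O)[C@]1(C)CC[C@H](CC(=O)OC)C[C@@H](CC=C(C)C)C(=C)OS(=O)(=O)C(F)(F)F
F3 | step 18 | methyl 2-[8-hydroxy-1-methyl-7-methylidene-6-(3-methylbut-2-en-1-yl)-12-(prop-1-en-2-yl)bicyclo[8.2.0]dodecan-4-yl]acetate (ring centres as in 30; C8 carbinol epimers) | C=C1C(O)C[C@@H]2C[C@H](C(=C)C)[C@@]2(C)CC[C@H](CC(=O)OC)C[C@H]1CC=C(C)C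
F4 | step 18 | C8 methyl carbonate of F3 | C=C1C(OC(=O)OC)C[C@@H]2C[C@H](C(=C)C)[C@@]2(C)CC[C@H](CC(=O)OC)C[C@H]1CC=C(C)C
F5 | step 5 | (3R,4S)-3-(but-3-en-1-yl)-4-ethenyl-3-methylcyclopentan-1-one | O=C1C[C@@](C)(CCC=C)[C@H](C=C)C1
F6 | step 5 | (3S,4R)-4-(but-3-en-1-yl)-3-ethenyl-2-hydroxy-4-methylcyclopentan-1-one (hydroxyl on the carbon next to the ethenyl-bearing carbon; carbinol epimers) | O=C1C[C@@](C)(CCC=C)[C@H](C=C)C1O
F7 | step 5 | methyl (3R,4S)-3-(but-3-en-1-yl)-4-formyl-3-methylhex-5-enoate | COC(=O)C[C@@](C)(CCC=C)[C@H](C=C)C=O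
F8 | step 5 | (4R,5S)-4-(but-3-en-1-yl)-5-ethenyl-4-methyloxan-2-one | O=C1C[C@@](C)(CCC=C)[C@H](C=C)CO1
F9 | step 5 | (3R,4S)-3-(but-3-en-1-yl)-4-(hydroxymethyl)-N-methoxy-N,3-dimethylhex-5-enamide | CON(C)C(=O)C[C@@](C)(CCC=C)[C@H](C=C)CO
F10 | step 5 | methanesulfonate of F9 | CON(C)C(=O)C[C@@](C)(CCC=C)[C@H](C=C)COS(C)(=O)=O
F11 | step 14 | (2E)-5-[(1S,2S,4R)-2-ethenyl-1-methyl-4-(prop-1-en-2-yl)cyclobutyl]pent-2-enoic acid | C=C(C)[C@H]1C[C@@H](C=C)[C@]1(C)CC/C=C/C(=O)O
F12 | step 14 | (4S)-3-{(2E)-5-[(1S,2S,4R)-2-ethenyl-1-methyl-4-(prop-1-en-2-yl)cyclobutyl]pent-2-enoyl}-4-phenyl-1,3-oxazolidin-2-one | C=C(C)[C@H]1C[C@@H](C=C)[C@]1(C)CC/C=C/C(=O)N1[C@@H](c2ccccc2)COC1=O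
F13 | step 14 | N-acyl (4S)-4-phenyl-1,3-oxazolidin-2-one analogue of ester 25 (same chain and centres; imide in place of the methyl ester) | C=C(C)[C@H]1C[C@@H](C=C)[C@]1(C)CC[C@H](CC(=O)N1[C@@H](c2ccccc2)COC1=O)C[C@@H](CC=C(C)C)[C@@H](C)O[Si](C)(C)C(C)(C)C
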